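**Plan**
1. Bleochrin B is an achiral bibenzyl. Ring A is hexasubstituted (OMe, OH, the bridge, three 4-hydroxybenzyl groups). Ring B is numbered from B1 (bridge carbon) to B6 (carbon bearing the fourth 4-hydroxybenzyl group) and carries its OH on B3.
2. Retrosynthetic cuts, in order: the five O–benzyl protecting bonds and the B6 benzylic C=O; B1–B2 and B5–B6 of ring B; the alkyne–acyl bond; the ArCH2–CH2 bond; the aryl–CHO bond; the three C-benzyl bonds of ring A.
3. Enabling feature: the B3 hydroxyl is para to B6 and meta to B1. A 1-methoxy-3-silyloxybutadiene gives exactly this placement when its CH2 end bonds to the β-carbon of an ynone whose carbonyl carbon becomes the B6 benzylic carbon.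
4. Forward order: ring A is completed first by threefold Friedel–Crafts benzylation; its bromide is turned into a but-3-ynyl chain and aroylated; ring B is then built from the open-chain ynone; ketone deoxygenation and debenzylation finish the synthesis.
5. Stereochemistry: there is none to set. The one sp3 stereocentre of the cycloadduct is racemic and vanishes on aromatization.

Key step: step 9

Assumption: all phenols are carried as benzyl ethers, so the benzyl-protected building blocks 2 and 13 (both purchasable) replace free 4-hydroxybenzyl and 4-hydroxybenzoyl units, and the end game is ionic hydrogenation followed by hydrogenolysis.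
Abbreviation: ArA = 3-(benzyloxy)-2,4,6-tris[4-(benzyloxy)benzyl]-5-methoxyphenyl, attached through C1.

**Step 1**
Reactants: 1 3-bromo-5-methoxyphenol; 2 4-(benzyloxy)benzyl alcohol
Product: 3 3-bromo-2,4,6-tris[4-(benzyloxy)benzyl]-5-methoxyphenol
Conditions: 2 (3.3 equiv, slow addition), TsOH·H2O (10 mol%), 1,1,1,3,3,3-hexafluoropropan-2-ol/CH2Cl2 (1:3), 0 °C to rt
Reagents that add atoms: 4-(benzyloxy)benzyl alcohol (compound 2), OCc1ccc(OCc2ccccc2)cc1
Why: Acid-catalysed Friedel–Crafts benzylation, in which the 4-(benzyloxy)benzyl cation attacks the three free positions of 1, each ortho or para to both oxygen substituents and far more nucleophilic than the mono-alkoxy pendant rings, so alkylation should stop once ring A is filled.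

**Step 2**
Reactants: 3 3-bromo-2,4,6-tris[4-(benzyloxy)benzyl]-5-methoxyphenol
Product: 4 ArA–Br [1-(benzyloxy)-3-bromo-2,4,6-tris[4-(benzyloxy)benzyl]-5-methoxybenzene]
Conditions: BnBr, K2CO3, DMF, 60 °C
Reagents that add atoms: benzyl bromide, BrCc1ccccc1
Why: Williamson ether synthesis; the phenoxide of the di-ortho-substituted phenol is still readily O-alkylated by the unhindered benzyl bromide in DMF.

**Step 3**
Reactants: 4 ArA–Br
Product: 6 ArA–CHO [3-(benzyloxy)-2,4,6-tris[4-(benzyloxy)benzyl]-5-methoxybenzaldehyde], via aryllithium 5 (not isolated)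
Conditions: n-BuLi, THF, –78 °C; DMF, –78 to 0 °C; then H2O
Reagents that add atoms: N,N-dimethylformamide, CN(C)C=O
Why: Bromine–lithium exchange at –78 °C is much faster than deprotonation of the diarylmethane CH2 groups, and the aryllithium adds to DMF to release the aldehyde on hydrolysis (Bouveault formylation).

**Step 4**
Reactants: 6 ArA–CHO
Product: 7 ArA–CH2OH [[3-(benzyloxy)-2,4,6-tris[4-(benzyloxy)benzyl]-5-methoxyphenyl]methanol]
Conditions: NaBH4, THF/MeOH, 0 °C to rt
Reagents that add atoms: none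
Why: Borohydride reduction of an aromatic aldehyde; no other group in 6 is reducible by NaBH4.

**Step 5**
Reactants: 7 ArA–CH2OH
Product: 8 ArA–CH2Br [1-(benzyloxy)-3-(bromomethyl)-2,4,6-tris[4-(benzyloxy)benzyl]-5-methoxybenzene]
Conditions: CBr4, PPh3, CH2Cl2, 0 °C
Reagents that add atoms: carbon tetrabromide, BrC(Br)(Br)Br
Why: Appel bromination under neutral conditions leaves the benzyl ethers untouched, and the bromide should be handleable because both ring oxygens are meta to the CH2Br carbon and do not assist ionization.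

**Step 6**
Reactants: 8 ArA–CH2Br; 9 1-(trimethylsilyl)propyne
Product: 11 ArA–CH2CH2C≡C–SiMe3 [[4-(ArA)but-1-yn-1-yl]trimethylsilane], via 3-lithio-1-(trimethylsilyl)propyne 10 (not isolated)
Conditions: 9, n-BuLi, THF, –78 °C; then 8, –78 to –20 °C
Reagents that add atoms: 1-(trimethylsilyl)propyne (compound 9), CC#C[Si](C)(C)C
Why: SN2 alkylation of a silyl-capped propargyl anion by a benzylic bromide; the silyl group blocks the acetylenic terminus and steers attack to the propargylic carbon, not the allenyl one.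

**Step 7**
Reactants: 11 ArA–CH2CH2C≡C–SiMe3
Product: 12 ArA–CH2CH2C≡CH [1-(benzyloxy)-3-(but-3-yn-1-yl)-2,4,6-tris[4-(benzyloxy)benzyl]-5-methoxybenzene]
Conditions: K2CO3 (0.2 equiv), MeOH/THF, rt
Reagents that add atoms: none
Why: Base-catalysed protodesilylation of an alkynylsilane by methoxide, a reaction to which aryl benzyl ethers are inert.

**Step 8**
Reactants: 12 ArA–CH2CH2C≡CH; 13 4-(benzyloxy)benzoyl chloride
Product: 14 5-(ArA)-1-[4-(benzyloxy)phenyl]pent-2-yn-1-one
Conditions: 13 (1.3 equiv), PdCl2(PPh3)2 (2 mol%), CuI (4 mol%), Et3N, THF, rt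
Reagents that add atoms: 4-(benzyloxy)benzoyl chloride (compound 13), O=C(Cl)c1ccc(OCc2ccccc2)cc1
Why: Acyl Sonogashira coupling; the copper acetylide transmetalates to the acylpalladium chloride formed by oxidative addition of 13 to zerovalent palladium, and reductive elimination gives the ynone without any strong base.

**Step 9**
Reactants: 14 5-(ArA)-1-[4-(benzyloxy)phenyl]pent-2-yn-1-one; 15 trans-1-methoxy-3-(trimethylsilyloxy)buta-1,3-diene
Product: 18 [4-(benzyloxy)phenyl][2-[2-(ArA)ethyl]-4-hydroxyphenyl]methanone, via cyclohexadiene cycloadduct 16 (not isolated), via aryl trimethylsilyl ether 17 (not isolated)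
Conditions: 15 (4 equiv, in portions), toluene, 110 °C, sealed tube; then 1 M HCl, THF, rt
Reagents that add atoms: trans-1-methoxy-3-(trimethylsilyloxy)buta-1,3-diene (compound 15), CO/C=C/C(=C)O[Si](C)(C)C
Why: The electron-rich diene 15 and the electron-poor triple bond of 14 combine in a thermal, concerted but asynchronous normal-demand Diels–Alder (4+2) cycloaddition, the closest known reaction type being the addition of 1-methoxy-3-silyloxybutadienes to acetylenic ketones that gives para-hydroxyaryl ketones. Ring B closes as a six-membered carbocycle by intermolecular (4+2) annulation in which B1–B2 and B5–B6 form in the same step, four ring carbons coming from 15 and two from the alkyne. Adduct 16 then loses methanol across B2/B5 to give arene 17, whose aryl silyl ether is hydrolysed by the dilute acid, and the gain of aromaticity makes the sequence irreversible. The only new stereocentre (B5 of 16) forms as a racemate under no control and is destroyed in the elimination, so no stereochemistry has to be secured. The step needs regioselectivity, and the diene secures it: its unsubstituted CH2 terminus, made the most nucleophilic carbon by both oxygen donors, bonds to the ynone β-carbon (B1), while the methoxy-bearing terminus bonds to the acyl-bearing carbon (B6), which puts the oxygen on B3. Chemoselectivity is secured by the substrate, which carries every phenol as a benzyl ether, so no acidic proton cleaves the silyl enol ether before it reacts.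

**Step 10**
Reactants: 18 [4-(benzyloxy)phenyl][2-[2-(ArA)ethyl]-4-hydroxyphenyl]methanone
Product: 19 4-[4-(benzyloxy)benzyl]-3-[2-(ArA)ethyl]phenol
Conditions: Et3SiH (5 equiv), TFA/CH2Cl2 (1:4), 0 °C to rt
Reagents that add atoms: none
Why: Ionic hydrogenation; protonation of the diaryl ketone, hydride transfer, ionization of the benzhydrol to a cation stabilized by two para-oxygenated rings and a second hydride transfer give the CH2 group, while the aryl benzyl ethers should tolerate brief exposure to dilute TFA.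

**Step 11**
Reactants: 19 4-[4-(benzyloxy)benzyl]-3-[2-(ArA)ethyl]phenol
Product: 20 Bleochrin B
Conditions: H2 (1 atm), 10% Pd/C, EtOAc/MeOH, rt
Reagents that add atoms: none
Why: Catalytic hydrogenolysis cleaves the five benzylic C–O bonds of the aryl benzyl ethers, whereas the diarylmethane C–C bonds, the bibenzyl bridge and the methyl ether are inert.

**Compound list**
1 | 3-bromo-5-methoxyphenol | COc1cc(O)cc(Br)c1 | starting material
2 | 4-(benzyloxy)benzyl alcohol | OCc1ccc(OCc2ccccc2)cc1 | starting material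
3 | 3-bromo-2,4,6-tris[4-(benzyloxy)benzyl]-5-methoxyphenol | COc1c(Cc2ccc(OCc3ccccc3)cc2)c(O)c(Cc2ccc(OCc3ccccc3)cc2)c(Br)c1Cc1ccc(OCc2ccccc2)cc1 | intermediate
4 | ArA–Br, 1-(benzyloxy)-3-bromo-2,4,6-tris[4-(benzyloxy)benzyl]-5-methoxybenzene | COc1c(Cc2ccc(OCc3ccccc3)cc2)c(OCc2ccccc2)c(Cc2ccc(OCc3ccccc3)cc2)c(Br)c1Cc1ccc(OCc2ccccc2)cc1 | intermediate
5 | ArA–Li, [3-(benzyloxy)-2,4,6-tris[4-(benzyloxy)benzyl]-5-methoxyphenyl]lithium (not isolated) | COc1c(Cc2ccc(OCc3ccccc3)cc2)c(OCc2ccccc2)c(Cc2ccc(OCc3ccccc3)cc2)c([Li])c1Cc1ccc(OCc2ccccc2)cc1 | intermediate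
6 | ArA–CHO, 3-(benzyloxy)-2,4,6-tris[4-(benzyloxy)benzyl]-5-methoxybenzaldehyde | COc1c(Cc2ccc(OCc3ccccc3)cc2)c(OCc2ccccc2)c(Cc2ccc(OCc3ccccc3)cc2)c(C=O)c1Cc1ccc(OCc2ccccc2)cc1 | intermediate
7 | ArA–CH2OH, [3-(benzyloxy)-2,4,6-tris[4-(benzyloxy)benzyl]-5-methoxyphenyl]methanol | COc1c(Cc2ccc(OCc3ccccc3)cc2)c(OCc2ccccc2)c(Cc2ccc(OCc3ccccc3)cc2)c(CO)c1Cc1ccc(OCc2ccccc2)cc1 | intermediate
8 | ArA–CH2Br, 1-(benzyloxy)-3-(bromomethyl)-2,4,6-tris[4-(benzyloxy)benzyl]-5-methoxybenzene | COc1c(Cc2ccc(OCc3ccccc3)cc2)c(OCc2ccccc2)c(Cc2ccc(OCc3ccccc3)cc2)c(CBr)c1Cc1ccc(OCc2ccccc2)cc1 | intermediate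
9 | 1-(trimethylsilyl)propyne | CC#C[Si](C)(C)C | starting material
10 | 3-lithio-1-(trimethylsilyl)propyne (not isolated) | [Li]CC#C[Si](C)(C)C | intermediate
11 | [4-(ArA)but-1-yn-1-yl]trimethylsilane | COc1c(Cc2ccc(OCc3ccccc3)cc2)c(OCc2ccccc2)c(Cc2ccc(OCc3ccccc3)cc2)c(CCC#C[Si](C)(C)C)c1Cc1ccc(OCc2ccccc2)cc1 | intermediate
12 | 1-(benzyloxy)-3-(but-3-yn-1-yl)-2,4,6-tris[4-(benzyloxy)benzyl]-5-methoxybenzene | COc1c(Cc2ccc(OCc3ccccc3)cc2)c(OCc2ccccc2)c(Cc2ccc(OCc3ccccc3)cc2)c(CCC#C)c1Cc1ccc(OCc2ccccc2)cc1 | intermediate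
13 | 4-(benzyloxy)benzoyl chloride | O=C(Cl)c1ccc(OCc2ccccc2)cc1 | starting material
14 | 5-(ArA)-1-[4-(benzyloxy)phenyl]pent-2-yn-1-one | COc1c(Cc2ccc(OCc3ccccc3)cc2)c(OCc2ccccc2)c(Cc2ccc(OCc3ccccc3)cc2)c(CCC#CC(=O)c2ccc(OCc3ccccc3)cc2)c1Cc1ccc(OCc2ccccc2)cc1 | intermediate
15 | trans-1-methoxy-3-(trimethylsilyloxy)buta-1,3-diene | CO/C=C/C(=C)O[Si](C)(C)C | starting material
16 | [4-(benzyloxy)phenyl][2-[2-(ArA)ethyl]-6-methoxy-4-(trimethylsilyloxy)cyclohexa-1,4-dien-1-yl]methanone, racemic (not isolated) | COc1c(Cc2ccc(OCc3ccccc3)cc2)c(OCc2ccccc2)c(Cc2ccc(OCc3ccccc3)cc2)c(CCC2=C(C(=O)c3ccc(OCc4ccccc4)cc3)C(OC)C=C(O[Si](C)(C)C)C2)c1Cc1ccc(OCc2ccccc2)cc1 | intermediate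
17 | [4-(benzyloxy)phenyl][2-[2-(ArA)ethyl]-4-(trimethylsilyloxy)phenyl]methanone (not isolated) | COc1c(Cc2ccc(OCc3ccccc3)cc2)c(OCc2ccccc2)c(Cc2ccc(OCc3ccccc3)cc2)c(CCc2cc(O[Si](C)(C)C)ccc2C(=O)c2ccc(OCc3ccccc3)cc2)c1Cc1ccc(OCc2ccccc2)cc1 | intermediate
18 | [4-(benzyloxy)phenyl][2-[2-(ArA)ethyl]-4-hydroxyphenyl]methanone | COc1c(Cc2ccc(OCc3ccccc3)cc2)c(OCc2ccccc2)c(Cc2ccc(OCc3ccccc3)cc2)c(CCc2cc(O)ccc2C(=O)c2ccc(OCc3ccccc3)cc2)c1Cc1ccc(OCc2ccccc2)cc1 | intermediate
19 | 4-[4-(benzyloxy)benzyl]-3-[2-(ArA)ethyl]phenol | COc1c(Cc2ccc(OCc3ccccc3)cc2)c(OCc2ccccc2)c(Cc2ccc(OCc3ccccc3)cc2)c(CCc2cc(O)ccc2Cc2ccc(OCc3ccccc3)cc2)c1Cc1ccc(OCc2ccccc2)cc1 | intermediate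
20 | Bleochrin B, 2,4,6-tris(4-hydroxybenzyl)-3-[2-[5-hydroxy-2-(4-hydroxybenzyl)phenyl]ethyl]-5-methoxyphenol | COc1c(Cc2ccc(O)cc2)c(O)c(Cc2ccc(O)cc2)c(CCc2cc(O)ccc2Cc2ccc(O)cc2)c1Cc1ccc(O)cc1 | target

**Step count**
Total: 11 steps. Longest linear sequence: 11 steps (1 to 20); compounds 2, 9, 13 and 15 are purchased.

**Steps most likely to fail**

Step 1 (threefold C-benzylation). Alkylation may stall after two benzyl groups on the increasingly crowded ring, while the surplus benzylic cation self-condenses or attacks the pendant rings, and acid-promoted benzyl transfer may scramble the substitution pattern. The fallback sets out from 1 and replaces electrophilic benzylation by cross-coupling. Triple iodination of 1 with N-iodosuccinimide (3.3 equiv, cat. TFA, MeCN) should give 3-bromo-2,4,6-triiodo-5-methoxyphenol F1. O-Benzylation (BnBr, K2CO3, DMF) gives 1-(benzyloxy)-3-bromo-2,4,6-triiodo-5-methoxybenzene F2. A threefold Negishi coupling with 4-(benzyloxy)benzylzinc chloride (from 4-(benzyloxy)benzyl chloride, zinc dust and LiCl in THF) under Pd(OAc)2/SPhos, relying on the faster oxidative addition of C–I over C–Br, returns to the route at 4.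

Step 9 (Diels–Alder/aromatization). The β-alkyl ynone with an electron-rich aroyl group may add too slowly, so that thermal decomposition and oligomerization of the diene outrun the cycloaddition. The fallback sets out from 12 and uses a more reactive dienophile, attaching the aryl group after ring B exists. Lithiation of 12 (n-BuLi, THF, –78 °C) and formylation with DMF, followed by aqueous work-up, should give 5-(ArA)pent-2-ynal F3. Cycloaddition with 15 at lower temperature (toluene, 60–80 °C) and the same acid work-up should give 2-[2-(ArA)ethyl]-4-hydroxybenzaldehyde F4, with the same B3/B6 relationship. Addition of 4-(benzyloxy)phenylmagnesium bromide (2.5 equiv, THF, 0 °C; the first equivalent is consumed by the phenol) gives the diaryl carbinol 4-[[4-(benzyloxy)phenyl](hydroxy)methyl]-3-[2-(ArA)ethyl]phenol F5. Et3SiH in TFA/CH2Cl2 reduces this carbinol directly, and the fallback comes back to the route at 19.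

Step 6 (propargylation). The strongly basic propargyl anion may abstract a proton from the doubly benzylic CH2 groups or undergo halogen–lithium exchange with the hindered benzylic bromide, leading to Wurtz-type homocoupling; some allenyl product may also form. The fallback sets out from 8 and builds the alkyne by homologation with a much weaker carbon base. Alkylation of lithioacetonitrile (MeCN, n-BuLi, THF, –78 °C) with 8 should give 3-(ArA)propanenitrile F6. DIBAL-H (toluene, –78 °C; aqueous acid work-up) gives 3-(ArA)propanal F7. Seyferth–Gilbert homologation with dimethyl (1-diazo-2-oxopropyl)phosphonate (K2CO3, MeOH, rt) returns to the route at 12.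

**Further compounds**
F1 | step 1 | 3-bromo-2,4,6-triiodo-5-methoxyphenol | COc1c(I)c(O)c(I)c(Br)c1I
F2 | step 1 | 1-(benzyloxy)-3-bromo-2,4,6-triiodo-5-methoxybenzene | COc1c(I)c(OCc2ccccc2)c(I)c(Br)c1I
F3 | step 9 | 5-(ArA)pent-2-ynal | COc1c(Cc2ccc(OCc3ccccc3)cc2)c(OCc2ccccc2)c(Cc2ccc(OCc3ccccc3)cc2)c(CCC#CC=O)c1Cc1ccc(OCc2ccccc2)cc1
F4 | step 9 | 2-[2-(ArA)ethyl]-4-hydroxybenzaldehyde | COc1c(Cc2ccc(OCc3ccccc3)cc2)c(OCc2ccccc2)c(Cc2ccc(OCc3ccccc3)cc2)c(CCc2cc(O)ccc2C=O)c1Cc1ccc(OCc2ccccc2)cc1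
F5 | step 9 | 4-[[4-(benzyloxy)phenyl](hydroxy)methyl]-3-[2-(ArA)ethyl]phenol, racemic | COc1c(Cc2ccc(OCc3ccccc3)cc2)c(OCc2ccccc2)c(Cc2ccc(OCc3ccccc3)cc2)c(CCc2cc(O)ccc2C(O)c2ccc(OCc3ccccc3)cc2)c1Cc1ccc(OCc2ccccc2)cc1
F6 | step 6 | 3-(ArA)propanenitrile | COc1c(Cc2ccc(OCc3ccccc3)cc2)c(OCc2ccccc2)c(Cc2ccc(OCc3ccccc3)cc2)c(CCC#N)c1Cc1ccc(OCc2ccccc2)cc1
F7 | step 6 | 3-(ArA)propanal | COc1c(Cc2ccc(OCc3ccccc3)cc2)c(OCc2ccccc2)c(Cc2ccc(OCc3ccccc3)cc2)c(CCC=O)c1Cc1ccc(OCc2ccccc2)cc1
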